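- The ash run ends at 73.9% other capture product on 1.5 equiv of second nucleophile, the oak run at 85.7% on 2.4 equiv; this gap between the two plateaus is the handle on the new flask.

common to all: substrate 20 mM

|  | first nucleophile | second nucleophile | remark | time |
|---|---|---|---|---|
| ash | 5 equiv | 1.5 equiv | run made earlier |  |
| oak | 5 equiv | 2.4 equiv | run made earlier |  |
| flask | 5.00 equiv | 1.10 equiv |  | 20 min |

| run | time / min | target / % | other capture product / % |
|---|---|---|---|
| ash | 3.00 | 2.4 | 38.9 |
| ash | 6.00 | 0.7 | 59.5 |
| ash | 10.0 | 1.4 | 69.0 |
| ash | 12.0 | 0 | 72.7 |
| ash | 15.0 | 0.6 | 72.7 |
| ash | 20.0 | 1.4 | 73.9 |
| oak | 1.33 | 1.6 | 21.8 |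
| oak | 4.00 | 0.9 | 52.6 |
| oak | 8.00 | 0.4 | 72.3 |
| oak | 10.0 | 0.7 | 76.5 |
| oak | 15.0 | 1.9 | 84.0 |
| oak | 20.0 | 0 | 85.7 |

(scatter of a reading: 1 percentage point)

- percentages count the substrate that a species holds: one side product counts as two
- steps that have been proposed: first nucleophile + intermediate -> target; substrate + target -> side product; first nucleophile -> decomposed reagent; second nucleophile + intermediate -> other capture product; intermediate -> solvolysis product; substrate -> intermediate

- ratio of target to other capture product at 10 s
- ratio of target to other capture product at 20 min
- which of target and other capture product there is more of at 20 min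

- Fastest rung: the intermediate, formed from substrate, goes to target with first nucleophile, to other capture product with second nucleophile, or to solvolysis product. The oak curve rises from its first reading without visible delay, so the intermediate does not appear to pile up.
- Next rung: in the oak run, target reads 1.6% at 1.33 min and 1.9% at 15.0 min, while other capture product climbs from 21.8% to 84.0%. Although first nucleophile is charged at 5.00 equiv, target doesn't keep pace, which points to an early end of its capture through the proposed decomposition of first nucleophile.
- Slow rung: the oak curve gives substrate a rate constant of 0.238 min⁻¹, a half-life of 2.91 min, and about 0.857% left at 20 min.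
- What remains is a split between second nucleophile and solvolysis. Integrated while c(second nucleophile) falls, the other capture product plus a level times the logarithm of charge over remainder equals the substrate charged, all in equivalents.
- The ash run gives 0.385 equiv and the oak run 0.324 equiv. Their mean, 0.354 equiv, is the break-even level: the level of second nucleophile at which capture and every other fate of the intermediate split evenly, the zero of the scale.
- For the new flask, this reckoning starts from the share at the charge, 75.6%, and averages each guess with what the balance returns: 67.2%, then 66.9% other capture product.
- The last two target readings of both runs average 0.975%, which makes the late ratio 0.0146. The first oak ratio, scaled to this charge, gives 0.160 as a low mark for 10 s.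
- The forecast gives 0.2 (0.1 to 0.38) at 10 s, above this mark, and 0.017 (0.006 to 0.035) at 20 min, above this ratio, with other capture product ahead, adding “so the ratio is about 0.2, poorly constrained”.
- The flask gives 0.348 at 10 s and 0.0194 at 20 min, with other capture product ahead at 66.7% against 1.29% of target.

    first nucleophile + intermediate → target (k = 7.20 L mol⁻¹ s⁻¹)
    substrate + target → side product (k = 0.0831 L mol⁻¹ s⁻¹)
    first nucleophile → decomposed reagent (k = 0.0647 s⁻¹)
    second nucleophile + intermediate → other capture product (k = 68.0 L mol⁻¹ s⁻¹)
    intermediate → solvolysis product (k = 0.440 s⁻¹)
    substrate → intermediate (k = 0.00411 s⁻¹)

- In this flask the decomposition of first nucleophile is the largest single effect on the ratio at 20 min: without that step the ratio is 0.512, against 0.0194 with it. At 20.0 min the flask still holds 39% of its own charge of second nucleophile, which is 0.433 equiv and above the break-even level of 0.354 equiv. A neighbour flask charged with 0.280 equiv of second nucleophile, otherwise the same, starts below that level, with a share at the charge of 44.2%. That neighbour ends with solvolysis product ahead, at 69.8% against 24.8% other capture product.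

The earlier runs and the new flask are simulated from invented constants; the scatter is artificial.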